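## Structural features

The target has three rings: ring A, a methyl 4-hydroxybenzoate; ring B, a 2,3-dihydrofuran (O1, C2, C3, C3a, C7a); and ring C, a cyclohexa-1,3-diene (C3a, C4, C5, C6, C7, C7a) fused to ring B through the C3a=C7a double bond. Ring A is bonded through C3' (ortho to the phenol) to C3; C2 carries a 2-hydroxypropan-2-yl group, C4 a methoxy group, C6 a hydroxyl and C7 a 3-phenylpropanoyl group. There are two pairs of adjacent stereocentres: C2/C3 (2R,3S, substituents cis on ring B) and C6/C7 (6S,7S, hydroxyl and acyl cis on ring C), the two pairs lying on opposite faces of the bicycle. Ring C is a bis-enol ether (O1–C7a=C3a–C4(OMe)=C5) that acid hydrolyses, and it holds a β-hydroxy ketone (C6–OH, C7 acyl) whose dehydration across C6–C7 would turn ring C into a benzene ring. Acid, base and any enolate next to C6 therefore threaten aromatization, and C7–H can also epimerize. The real difficulties are the hindered bond between C3' of an ortho-oxygenated arene and C3 of a cis-2,3-disubstituted dihydrofuran, and the late placing of the C7 acyl group cis to the C6 oxygen without losing that oxygen. The key step exploits the 1,3,4-pattern of ring A: C1' (with its ester), C2', C5' and C6' map onto C5, C6, C3 and C4 of methyl coumalate, and C3'/C4' with the phenol oxygen are the two carbons of a silyl ynol ether that already sits on C3.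

## Logic of the disconnections

33 ⇒ 32 ⇒ 31. The last bonds formed are three O–H bonds (three O–Si bonds cut) and the C7–H bond. C7–H is traced back to C7–Cl in 31 because reductive cleavage of the halide gives the C7 enolate at one defined position and only for an instant. The gain is that the one base-sensitive stereocentre is set at the very end. The demand is that protonation at C7, on the face away from the C6 silyloxy group, is faster than loss of that group.

31 ⇒ 29. The cuts are the O–CH3 bond at C4 and the C4=C5 double bond, back to the C4 ketone and C5H2. Alkylation on the carbonyl oxygen of a vinylogous ester needs no base, and with C7 fully substituted only C5 can give up a proton. Ring C returns to the robust 4-ketone. The forward step must methylate O4 only and use a hindered amine that does not remove HCl across C6–C7.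

29 ⇒ 25 + 26. The cuts are the C7–C(acyl) bond and the C7–Cl bond. The γ-carbon of a vinylogous ester is reached through its dienolate, so the acyl carbon is brought in as the aldehyde 26; oxidation and chlorination then turn the very acidic C7–H of 28 into a stable quaternary centre. The whole side chain is removed in one cut. The forward step must deprotonate C7 and not C5, and 28 must not be left standing.

25 ⇒ 22 + 23 (key). The cuts are C2'–C3' and C4'–C5' of ring A. They are made here because the ester-bearing four-carbon unit is a 2-pyrone and the oxygenated C3'–C4' pair is an ynol ether, so the crowded aryl–C3 bond never has to be formed as such. Ring A disappears and a two-carbon alkyne remains on C3. The forward step must place oxygen para to the ester, and the ynol ether must survive heating.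

22 ⇒ 18. The cut is the O–C(sp) bond (with its O–Si bond). The oxygen is added to the terminal alkyne of 18 by oxidation of its lithium acetylide, so the sensitive ynol ether exists for one step only. The demand is that the C4 ketone be masked (as 19) first; otherwise the base would make an enolate next to the C6 silyloxy group.

18 ⇒ 17 ⇒ 14 + 7. The cuts are O1–C7a, then C3–C3a. O1–C7a is an exchange of the methoxy group of 17 for the side-chain hydroxyl, so the methoxy-bearing carbon fixes where O1 goes and C6 keeps its relation to ring B. C3–C3a is cut to a vinyl anion (from 14) and the epoxide 7: opening at the propargylic carbon with inversion turns a trans epoxide into the cis-2,3 pattern. This gives two fragments of similar size, each of defined configuration. The forward step needs a true carbanion at C3a, because the neutral vinylogous ester would attack an activated epoxide through its carbonyl oxygen, and the attack must be SN2 at the propargylic carbon.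

14 ⇒ 12 ⇒ 11 ⇒ 10 ⇒ 9 ⇒ 8. The cuts are C–Br and the enol O–Si bond of 14, the O–Si bond of 12, the separation of enantiomers (10 to 11), the O–CH3 bond of 10 and two C–H bonds of 9. Since 9 is symmetric, chirality can only come from telling its two carbonyl carbons apart, which the methyl enol ether does. The demand is a resolution at the stage of 10.

7 ⇒ 6 ⇒ 4 + 5, and 4 ⇒ 2 ⇒ 1. The cuts are the two C–O bonds of the epoxide (reagent-controlled epoxidation of an E-enyne), the C(sp2)–C(sp) bond, the C–I bond and an O–Si bond. This leads back to two commercial alkynes. The epoxidation must be selective for one alkene face and must leave the alkyne alone.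

## Other disconnections considered

Alternative 1: The cut is the C4=C5 double bond. In the forward direction the acyclic diene A1, which carries a 1-methoxyvinyl group on C3a and a vinyl group on C6, would be closed by ring-closing metathesis with (H2IMes)(PCy3)Cl2Ru=CHPh (second-generation Grubbs catalyst). Ethylene is lost and the product is A2, the target as its 6-O-triethylsilyl ether.
- In favour: the last C–C bond forms under neutral conditions; the methyl enol ether is carried in ready-made; C6 and C7 can be set by an acyclic aldol reaction; and no enolate is ever generated on a ring that can aromatize. On this point the alternative is the better plan, since it avoids the γ-functionalization and the late protonation of the chosen route.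
- Against: a ruthenium carbene that meets the enol ether first gives an unreactive alkoxycarbene; the product is a conjugated dialkoxy diene, a poor and reversible metathesis product; and A1 holds a β-silyloxy ketone whose C7–H is activated by the ketone and by ring B, so retro-aldol cleavage and epimerization are open before the ring is closed.
- Comparison: on structure it solves ring C but leaves the ring A–C3 bond unsolved. On mechanism it is less secure than a pyrone cycloaddition. On step economy it is about equal.

Alternative 2: The cuts are C4'–O, C3'–C3 and C3–C3a. In the forward direction the aryne A3 would add the carbonyl group of aldehyde A4; the benzoxete would open to an ortho-quinone methide, which would be trapped at C3 by the enone A5 (the enantiomer of 12) to give A6.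
- In favour: three bonds around the crowded C3 and the phenol oxygen form in one flask. The methoxy group of A5 is already the C4 methoxy group of the target, so closure of ring B onto the ketone would give the dienol ether directly. In convergence and step count this is the better plan, and it needs no late O-methylation.
- Against: the aldehyde oxygen has little reason to choose the carbon para to the ester of A3; the α-carbon of A5 is a weak nucleophile and ortho-quinone methides readily give chromans by [4+2] addition; C3 would be set only by acyclic induction from the dioxolane; the free phenol can close a six-membered ring onto the ketone in competition with ring B; and C7 would still have to be acylated next to the acid-labile dienol ether.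
- Comparison: on structure it is the most direct. On mechanism it has three unsecured selectivities where the chosen plan has a stereospecific epoxide opening and a polarity-matched cycloaddition. On step economy it is clearly shorter if those selectivities hold.

Alternative 3: The cut is the C2–C3 bond. In the forward direction the diazo compound A7 would lose nitrogen with a chiral dirhodium tetracarboxylate such as Rh2(S-PTTL)4 (divalent rhodium), and the carbene would insert into a C2–H bond next to O1 to give A8, the tert-butyldimethylsilyl analogue of 25.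
- In favour: ring B and both of its stereocentres arise in one catalytic step; 1,5-insertion next to oxygen is known to favour cis-2,3-dihydrobenzofurans; ring A is bought as an arene; and no ynol ether is needed. In step count up to A8, and in avoiding the two most delicate steps of the chosen route (ynol ether formation and cycloaddition), it is the better plan.
- Against: the carbene carbon is flanked by the C4 carbonyl oxygen, which can close a furan, and vinyl diazo compounds cyclize to pyrazoles; A7 would have to be made by hydrazone oxidation at a hindered diaryl-type ketone; the sense of insertion rests on catalyst control with a remote C6 stereocentre, so two diastereomers are possible; and the aryl–C3 bond is still made at a crowded position, though as an sp2 ketone.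
- Comparison: the endgame from A8 is the same as from 25, so the two plans are equal there. On mechanism the chosen plan sets C2 and C3 by inversion at a defined epoxide, which is the more predictable control.

Key step: step 14

Assumption: in step 7 the lipase is taken to acylate the (S)-alcohol faster, as the size rule for secondary alcohols predicts when the methoxy-bearing arm is the larger one; if its preference is the reverse, the (R)-acetate would be collected and cleaved with K2CO3 in methanol.

## Steps

Step 1
Reactants: 1 2-methylbut-3-yn-2-ol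
Product: 2 triethyl[(2-methylbut-3-yn-2-yl)oxy]silane
Conditions: Et3SiOTf, 2,6-lutidine, CH2Cl2, 0 °C
Reagents that add atoms: triethylsilyl trifluoromethanesulfonate, CC[Si](CC)(CC)OS(=O)(=O)C(F)(F)F
Why: Silylation of a tertiary alcohol with a silyl triflate and a hindered base; the ether protects the carbinol through every later step and is cleaved by fluoride at the end.

Step 2
Reactants: 2 triethyl[(2-methylbut-3-yn-2-yl)oxy]silane
Product: 4 triethyl{[(3E)-4-iodo-2-methylbut-3-en-2-yl]oxy}silane, via vinylstannane 3 (not isolated)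
Conditions: Bu3SnH, PdCl2(PPh3)2 (2 mol%), THF, 0 °C to rt; then I2, CH2Cl2, 0 °C
Reagents that add atoms: iodine, II
Why: Palladium-catalysed hydrostannation is a syn addition that puts tin on the terminal carbon, away from the quaternary centre, and iododestannylation proceeds with retention, so the E-iodoalkene should result.

Step 3
Reactants: 4 triethyl{[(3E)-4-iodo-2-methylbut-3-en-2-yl]oxy}silane; 5 ethynyltrimethylsilane
Product: 6 triethyl{[(3E)-2-methyl-6-(trimethylsilyl)hex-3-en-5-yn-2-yl]oxy}silane
Conditions: PdCl2(PPh3)2 (3 mol%), CuI (5 mol%), Et3N, THF, rt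
Reagents that add atoms: none
Why: Sonogashira coupling of an alkenyl iodide with a terminal alkyne keeps the E geometry; the trimethylsilyl group blocks the alkyne terminus for steps 4 and 10.

Step 4
Reactants: 6 triethyl{[(3E)-2-methyl-6-(trimethylsilyl)hex-3-en-5-yn-2-yl]oxy}silane
Product: 7 (2R,3S)-2-[2-(triethylsilyloxy)propan-2-yl]-3-[(trimethylsilyl)ethynyl]oxirane (trans)
Conditions: ent-Shi ketone (1,2:4,5-di-O-isopropylidene-β-L-erythro-2,3-hexodiulo-2,6-pyranose, 30 mol%), KHSO5 (as Oxone), K2CO3, Bu4NHSO4, MeCN–CH2(OMe)2–aqueous Na2B4O7 buffer, 0 °C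
Reagents that add atoms: potassium peroxymonosulfate, [K+].[O-]S(=O)(=O)OO
Why: Shi epoxidation; the chiral dioxirane transfers oxygen to one face of a trans-disubstituted alkene through a spiro transition state and conjugated enynes react at the alkene only, so the L-series ketone should give the (2R,3S) trans epoxide. Any minor enantiomer becomes a diastereomer after step 10 and is removed there.

Step 5
Reactants: 8 phloroglucinol (benzene-1,3,5-triol)
Product: 9 5-hydroxycyclohexane-1,3-dione
Conditions: NaBH4, H2O, 20 °C; then acidic ion-exchange resin (H+ form), 0 °C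
Reagents that add atoms: none
Why: Hydride reduction of the keto tautomer of phloroglucinol; the product is kept cold and only briefly acidic because it dehydrates to resorcinol.

Step 6
Reactants: 9 5-hydroxycyclohexane-1,3-dione
Product: 10 rac-5-hydroxy-3-methoxycyclohex-2-en-1-one
Conditions: Me3SiCHN2, MeOH–toluene (1:4), 0 °C
Reagents that add atoms: trimethylsilyldiazomethane, C[Si](C)(C)C=[N+]=[N-]
Why: O-Methylation of the acidic enol of a cyclic 1,3-dione under neutral conditions; the secondary alcohol is not acidic enough to react, and the enol ether makes C5 a stereocentre.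

Step 7
Reactants: 10 rac-5-hydroxy-3-methoxycyclohex-2-en-1-one
Product: 11 (5R)-5-hydroxy-3-methoxycyclohex-2-en-1-one
Conditions: Candida antarctica lipase B (immobilized), vinyl acetate, tert-butyl methyl ether, 30 °C, stopped just beyond half conversion
Reagents that add atoms: none
Why: Enzymatic kinetic resolution by irreversible transesterification; the (S)-alcohol should be acetylated and the (R)-alcohol recovered, the two being separated by chromatography.

Step 8
Reactants: 11 (5R)-5-hydroxy-3-methoxycyclohex-2-en-1-one
Product: 12 (5R)-5-(tert-butyldimethylsilyloxy)-3-methoxycyclohex-2-en-1-one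
Conditions: tBuMe2SiCl, imidazole, DMF, rt
Reagents that add atoms: tert-butyldimethylsilyl chloride, CC(C)(C)[Si](C)(C)Cl
Why: Standard silylation of a secondary alcohol; the bulky ether later shields one face of C7.

Step 9
Reactants: 12 (5R)-5-(tert-butyldimethylsilyloxy)-3-methoxycyclohex-2-en-1-one
Product: 14 (6R)-3-bromo-2,6-bis(tert-butyldimethylsilyloxy)-4-methoxycyclohexa-1,3-diene, via bromo enone 13 (not isolated)
Conditions: N-bromosuccinimide, CH2Cl2, 0 °C; then Et3N, tBuMe2SiOTf, 0 °C
Reagents that add atoms: N-bromosuccinimide, O=C1CCC(=O)N1Br; tert-butyldimethylsilyl trifluoromethanesulfonate, CC(C)(C)[Si](C)(C)OS(=O)(=O)C(F)(F)F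
Why: Electrophilic bromination of a vinylogous ester at its α-carbon, then soft enolization to the silyl dienol ether; the ketone is thereby masked without an alkali enolate next to the silyloxy group, and the methoxy group still marks the carbon that will become C7a.

Step 10
Reactants: 14 (6R)-3-bromo-2,6-bis(tert-butyldimethylsilyloxy)-4-methoxycyclohexa-1,3-diene; 7 (2R,3S)-2-[2-(triethylsilyloxy)propan-2-yl]-3-[(trimethylsilyl)ethynyl]oxirane
Product: 17 (5R)-5-(tert-butyldimethylsilyloxy)-2-[(3S,4R)-4-hydroxy-5-methyl-5-(triethylsilyloxy)hex-1-yn-3-yl]-3-methoxycyclohex-2-en-1-one, via vinyllithium 15 (not isolated), via silylated hydroxy diene 16 (not isolated)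
Conditions: tert-butyllithium (2 equiv), Et2O, −78 °C; BF3·OEt2 then 7, −78 °C; aqueous NaHCO3; crude product in THF, Bu4NF, −40 to 0 °C, AcOH quench
Reagents that add atoms: none
Why: Bromine–lithium exchange, then BF3-assisted SN2 opening of the epoxide by the vinyllithium at the propargylic carbon (the other carbon is neopentyl-like and the silyl cap disfavours SN2'), so C3 is set by inversion and C2 is carried over unchanged. Fluoride then cleaves the enol silyl ether and the C-silyl group, returning the ketone at the carbon that was silylated.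

Step 11
Reactants: 17 (5R)-5-(tert-butyldimethylsilyloxy)-2-[(3S,4R)-4-hydroxy-5-methyl-5-(triethylsilyloxy)hex-1-yn-3-yl]-3-methoxycyclohex-2-en-1-one
Product: 18 (2R,3S,6R)-6-(tert-butyldimethylsilyloxy)-3-ethynyl-2-[2-(triethylsilyloxy)propan-2-yl]-3,5,6,7-tetrahydro-1-benzofuran-4(2H)-one
Conditions: pyridinium p-toluenesulfonate (10 mol%), benzene, 5 Å molecular sieves, 50 °C
Reagents that add atoms: none
Why: Acid-catalysed intramolecular transetherification of a vinylogous ester: the hydroxyl adds to the methoxy-bearing carbon of the protonated enone (5-exo with respect to the C=O+ bond) and methanol is lost, so O1 goes to C7a and the trans epoxide ends as the cis-2,3 ring.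

Step 12
Reactants: 18 (2R,3S,6R)-6-(tert-butyldimethylsilyloxy)-3-ethynyl-2-[2-(triethylsilyloxy)propan-2-yl]-3,5,6,7-tetrahydro-1-benzofuran-4(2H)-one
Product: 19 (2R,3S,6R)-6-(tert-butyldimethylsilyloxy)-3-ethynyl-4-(triethylsilyloxy)-2-[2-(triethylsilyloxy)propan-2-yl]-2,3,6,7-tetrahydro-1-benzofuran
Conditions: Et3SiOTf, Et3N, CH2Cl2, −78 to 0 °C
Reagents that add atoms: triethylsilyl trifluoromethanesulfonate, CC[Si](CC)(CC)OS(=O)(=O)C(F)(F)F
Why: Soft enolization of the vinylogous ester to a silyl dienol ether; this removes the only C–H bonds that would compete with the alkyne for base in step 13, and either regioisomer of the dienol ether would return the same ketone.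

Step 13
Reactants: 19 (2R,3S,6R)-6-(tert-butyldimethylsilyloxy)-3-ethynyl-4-(triethylsilyloxy)-2-[2-(triethylsilyloxy)propan-2-yl]-2,3,6,7-tetrahydro-1-benzofuran
Product: 22 (2R,3S,6R)-6-(tert-butyldimethylsilyloxy)-2-[2-(triethylsilyloxy)propan-2-yl]-3-[(triisopropylsilyloxy)ethynyl]-3,5,6,7-tetrahydro-1-benzofuran-4(2H)-one, via lithium ynolate 20 (not isolated), via masked ynol ether 21 (not isolated)
Conditions: LiN(SiMe3)2, THF, −78 °C; LiOOtBu (from tBuOOH and LiN(SiMe3)2), −78 to 0 °C; iPr3SiOTf, −78 to 0 °C; then K2CO3, MeOH, 0 °C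
Reagents that add atoms: tert-butyl hydroperoxide, CC(C)(C)OO; triisopropylsilyl trifluoromethanesulfonate, CC(C)[Si](C(C)C)(C(C)C)OS(=O)(=O)C(F)(F)F
Why: Oxidation of a lithium acetylide by lithium tert-butyl peroxide to the ynolate and O-silylation with a bulky silyl triflate, the standard route to silyl ynol ethers. Basic methanolysis then cleaves only the enol silyl ether, since the hindered ynol ether is stable to base.

Step 14
Reactants: 22 (2R,3S,6R)-6-(tert-butyldimethylsilyloxy)-2-[2-(triethylsilyloxy)propan-2-yl]-3-[(triisopropylsilyloxy)ethynyl]-3,5,6,7-tetrahydro-1-benzofuran-4(2H)-one; 23 methyl coumalate (methyl 2-oxo-2H-pyran-5-carboxylate)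
Product: 25 methyl 3-[(2R,3S,6R)-6-(tert-butyldimethylsilyloxy)-4-oxo-2-[2-(triethylsilyloxy)propan-2-yl]-2,3,4,5,6,7-hexahydro-1-benzofuran-3-yl]-4-(triisopropylsilyloxy)benzoate, via bicyclic lactone 24 (not isolated)
Conditions: 23 (2 equiv), toluene, 100 °C, sealed tube
Reagents that add atoms: none
Why: Inverse-electron-demand Diels–Alder reaction of a 2-pyrone with an electron-rich alkyne followed by cycloreversion, the reaction type by which methyl coumalate is turned into benzoates with ynamines, alkoxyalkynes and ketene acetals. The ynol ether has its large HOMO coefficient on the carbon that carries C3, and the pyrone is most electrophilic at C6 (β to the ester and vinylogous to the lactone carbonyl), so the C3'–C2' bond should form ahead of the C4'–C5' bond. Lactone 24 should not persist: a retro-[4+2] expels CO2 and leaves the benzene ring. Ring A is thus closed by a [4+2] cycloaddition, four pyrone carbons and the two alkyne carbons joining in one suprafacial event, and not by attack of a chain end. No stereocentre is created; C3 is only a σ-bonded neighbour and keeps its configuration, as do C2 and C6. The step needs one regiochemistry (oxygen para and C3 meta to the ester), which the polarity match secures, and chemoselectivity for the ynol ether over the push-pull alkene of ring C, which is electronically mismatched with the electron-poor diene. The crowded aryl–C3 bond is never made by coupling, because the arene is assembled on a carbon that is already in place.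

Step 15
Reactants: 25 methyl 3-[(2R,3S,6R)-6-(tert-butyldimethylsilyloxy)-4-oxo-2-[2-(triethylsilyloxy)propan-2-yl]-2,3,4,5,6,7-hexahydro-1-benzofuran-3-yl]-4-(triisopropylsilyloxy)benzoate; 26 3-phenylpropanal
Product: 27 methyl 3-[(2R,3S,6S)-6-(tert-butyldimethylsilyloxy)-7-(1-hydroxy-3-phenylpropyl)-4-oxo-2-[2-(triethylsilyloxy)propan-2-yl]-2,3,4,5,6,7-hexahydro-1-benzofuran-3-yl]-4-(triisopropylsilyloxy)benzoate (mixture at C7 and at the carbinol carbon)
Conditions: Al(OC6H3-2,6-Ph2)3 (3.3 equiv), toluene, −78 °C; LiN(iPr)2, THF, −78 °C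
Reagents that add atoms: none
Why: Vinylogous aldol reaction under a bulky aluminium phenoxide: complexation of the C4 carbonyl shields C5, so the amide base should remove a C7 proton and the dienolate adds to the complexed aldehyde at C7. The two new stereocentres need no control because both are erased in steps 16 and 18.

Step 16
Reactants: 27 methyl 3-[(2R,3S,6S)-6-(tert-butyldimethylsilyloxy)-7-(1-hydroxy-3-phenylpropyl)-4-oxo-2-[2-(triethylsilyloxy)propan-2-yl]-2,3,4,5,6,7-hexahydro-1-benzofuran-3-yl]-4-(triisopropylsilyloxy)benzoate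
Product: 29 methyl 3-[(2R,3S,6S)-6-(tert-butyldimethylsilyloxy)-7-chloro-4-oxo-7-(3-phenylpropanoyl)-2-[2-(triethylsilyloxy)propan-2-yl]-2,3,4,5,6,7-hexahydro-1-benzofuran-3-yl]-4-(triisopropylsilyloxy)benzoate (configuration at C7 not controlled), via acyl ketone 28 (not isolated)
Conditions: Dess–Martin periodinane, CH2Cl2, 0 °C; then N-chlorosuccinimide, 0 °C to rt
Reagents that add atoms: N-chlorosuccinimide, O=C1CCC(=O)N1Cl
Why: Dess–Martin oxidation, then electrophilic chlorination of the resulting vinylogous 1,3-diketone at its only unhindered nucleophilic carbon, C7. Ketone 28 has an acidic C7–H β to the silyloxy group and is chlorinated in the same flask, which removes that proton and leaves a latent C7 enolate.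

Step 17
Reactants: 29 methyl 3-[(2R,3S,6S)-6-(tert-butyldimethylsilyloxy)-7-chloro-4-oxo-7-(3-phenylpropanoyl)-2-[2-(triethylsilyloxy)propan-2-yl]-2,3,4,5,6,7-hexahydro-1-benzofuran-3-yl]-4-(triisopropylsilyloxy)benzoate
Product: 31 methyl 3-[(2R,3S,6S)-6-(tert-butyldimethylsilyloxy)-7-chloro-4-methoxy-7-(3-phenylpropanoyl)-2-[2-(triethylsilyloxy)propan-2-yl]-2,3,6,7-tetrahydro-1-benzofuran-3-yl]-4-(triisopropylsilyloxy)benzoate, via oxocarbenium salt 30 (not isolated)
Conditions: Me3OBF4, CH2Cl2, 0 °C to rt; then iPr2NEt, −78 to 0 °C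
Reagents that add atoms: trimethyloxonium tetrafluoroborate, C[O+](C)C.F[B-](F)(F)F
Why: O-Alkylation of a vinylogous ester at its strongly basic carbonyl oxygen by an oxonium salt, then deprotonation of the 1,3-dialkoxyallyl cation by a hindered amine; C7 has no hydrogen, so only C5 can lose a proton and the C4(OMe)=C5 enol ether forms without any enolate.

Step 18
Reactants: 31 methyl 3-[(2R,3S,6S)-6-(tert-butyldimethylsilyloxy)-7-chloro-4-methoxy-7-(3-phenylpropanoyl)-2-[2-(triethylsilyloxy)propan-2-yl]-2,3,6,7-tetrahydro-1-benzofuran-3-yl]-4-(triisopropylsilyloxy)benzoate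
Product: 32 methyl 3-[(2R,3S,6S,7S)-6-(tert-butyldimethylsilyloxy)-4-methoxy-7-(3-phenylpropanoyl)-2-[2-(triethylsilyloxy)propan-2-yl]-2,3,6,7-tetrahydro-1-benzofuran-3-yl]-4-(triisopropylsilyloxy)benzoate
Conditions: SmI2 (2.5 equiv), THF–MeOH, −78 °C
Reagents that add atoms: none
Why: Reductive cleavage of an α-chloro ketone by divalent samarium gives the enolate at C7 only, and methanol present in the flask protonates it at once at the α-carbon. The proton should enter anti to the bulky C6 silyloxy group, which places the acyl group cis to that oxygen (7S).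

Step 19
Reactants: 32 methyl 3-[(2R,3S,6S,7S)-6-(tert-butyldimethylsilyloxy)-4-methoxy-7-(3-phenylpropanoyl)-2-[2-(triethylsilyloxy)propan-2-yl]-2,3,6,7-tetrahydro-1-benzofuran-3-yl]-4-(triisopropylsilyloxy)benzoate
Product: 33 methyl 4-hydroxy-3-[(2R,3S,6S,7S)-6-hydroxy-2-(2-hydroxypropan-2-yl)-4-methoxy-7-(3-phenylpropanoyl)-2,3,6,7-tetrahydro-1-benzofuran-3-yl]benzoate
Conditions: Bu4NF, AcOH (1:1), THF, 0 °C to rt
Reagents that add atoms: none
Why: Fluoride-mediated cleavage of the aryl, tertiary and secondary silyl ethers; acetic acid keeps the medium near neutral, so neither the enol ethers nor the β-hydroxy ketone should be harmed.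

## Compound list

1 | 2-methylbut-3-yn-2-ol | CC(C)(O)C#C | starting material
2 | triethyl[(2-methylbut-3-yn-2-yl)oxy]silane | CC[Si](CC)(CC)OC(C)(C)C#C | intermediate
3 | (E)-tributyl[3-methyl-3-(triethylsilyloxy)but-1-en-1-yl]stannane (not isolated) | CCCC[Sn](CCCC)(CCCC)/C=C/C(C)(C)O[Si](CC)(CC)CC | intermediate
4 | triethyl{[(3E)-4-iodo-2-methylbut-3-en-2-yl]oxy}silane | CC[Si](CC)(CC)OC(C)(C)/C=C/I | intermediate
5 | ethynyltrimethylsilane | C[Si](C)(C)C#C | starting material
6 | triethyl{[(3E)-2-methyl-6-(trimethylsilyl)hex-3-en-5-yn-2-yl]oxy}silane | CC[Si](CC)(CC)OC(C)(C)/C=C/C#C[Si](C)(C)C | intermediate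
7 | (2R,3S)-2-[2-(triethylsilyloxy)propan-2-yl]-3-[(trimethylsilyl)ethynyl]oxirane | C[Si](C)(C)C#C[C@@H]1O[C@H]1C(C)(C)O[Si](CC)(CC)CC | intermediate
8 | phloroglucinol | Oc1cc(O)cc(O)c1 | starting material
9 | 5-hydroxycyclohexane-1,3-dione | O=C1CC(O)CC(=O)C1 | intermediate
10 | rac-5-hydroxy-3-methoxycyclohex-2-en-1-one (racemate) | COC1=CC(=O)CC(O)C1 | intermediate
11 | (5R)-5-hydroxy-3-methoxycyclohex-2-en-1-one | COC1=CC(=O)C[C@H](O)C1 | intermediate
12 | (5R)-5-(tert-butyldimethylsilyloxy)-3-methoxycyclohex-2-en-1-one | COC1=CC(=O)C[C@H](O[Si](C)(C)C(C)(C)C)C1 | intermediate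
13 | (5R)-2-bromo-5-(tert-butyldimethylsilyloxy)-3-methoxycyclohex-2-en-1-one (not isolated) | COC1=C(Br)C(=O)C[C@H](O[Si](C)(C)C(C)(C)C)C1 | intermediate
14 | (6R)-3-bromo-2,6-bis(tert-butyldimethylsilyloxy)-4-methoxycyclohexa-1,3-diene | COC1=C(Br)C(O[Si](C)(C)C(C)(C)C)=C[C@H](O[Si](C)(C)C(C)(C)C)C1 | intermediate
15 | 3-lithio analogue of 14 (not isolated) | COC1=C([Li])C(O[Si](C)(C)C(C)(C)C)=C[C@H](O[Si](C)(C)C(C)(C)C)C1 | intermediate
16 | 3-[4-hydroxy-5-methyl-5-(triethylsilyloxy)-1-(trimethylsilyl)hex-1-yn-3-yl] analogue of 14, configurations as in 17 (not isolated) | COC1=C([C@H](C#C[Si](C)(C)C)[C@@H](O)C(C)(C)O[Si](CC)(CC)CC)C(O[Si](C)(C)C(C)(C)C)=C[C@H](O[Si](C)(C)C(C)(C)C)C1 | intermediate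
17 | (5R)-5-(tert-butyldimethylsilyloxy)-2-[(3S,4R)-4-hydroxy-5-methyl-5-(triethylsilyloxy)hex-1-yn-3-yl]-3-methoxycyclohex-2-en-1-one | COC1=C([C@H](C#C)[C@@H](O)C(C)(C)O[Si](CC)(CC)CC)C(=O)C[C@H](O[Si](C)(C)C(C)(C)C)C1 | intermediate
18 | (2R,3S,6R)-6-(tert-butyldimethylsilyloxy)-3-ethynyl-2-[2-(triethylsilyloxy)propan-2-yl]-3,5,6,7-tetrahydro-1-benzofuran-4(2H)-one | C#C[C@H]1C2=C(O[C@H]1C(C)(C)O[Si](CC)(CC)CC)C[C@@H](O[Si](C)(C)C(C)(C)C)CC2=O | intermediate
19 | (2R,3S,6R)-6-(tert-butyldimethylsilyloxy)-3-ethynyl-4-(triethylsilyloxy)-2-[2-(triethylsilyloxy)propan-2-yl]-2,3,6,7-tetrahydro-1-benzofuran | C#C[C@H]1C2=C(O[C@H]1C(C)(C)O[Si](CC)(CC)CC)C[C@@H](O[Si](C)(C)C(C)(C)C)C=C2O[Si](CC)(CC)CC | intermediate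
20 | lithium ynolate of 19 (oxygen on the alkyne terminus; not isolated) | [Li+].[O-]C#C[C@H]1C2=C(O[C@H]1C(C)(C)O[Si](CC)(CC)CC)C[C@@H](O[Si](C)(C)C(C)(C)C)C=C2O[Si](CC)(CC)CC | intermediate
21 | 4-O-triethylsilyl dienol ether of 22 (not isolated) | CC(C)[Si](C(C)C)(C(C)C)OC#C[C@H]1C2=C(O[C@H]1C(C)(C)O[Si](CC)(CC)CC)C[C@@H](O[Si](C)(C)C(C)(C)C)C=C2O[Si](CC)(CC)CC | intermediate
22 | (2R,3S,6R)-6-(tert-butyldimethylsilyloxy)-2-[2-(triethylsilyloxy)propan-2-yl]-3-[(triisopropylsilyloxy)ethynyl]-3,5,6,7-tetrahydro-1-benzofuran-4(2H)-one | CC(C)[Si](C(C)C)(C(C)C)OC#C[C@H]1C2=C(O[C@H]1C(C)(C)O[Si](CC)(CC)CC)C[C@@H](O[Si](C)(C)C(C)(C)C)CC2=O | intermediate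
23 | methyl coumalate (methyl 2-oxo-2H-pyran-5-carboxylate) | COC(=O)C1=COC(=O)C=C1 | starting material
24 | 2-oxabicyclo[2.2.2]octa-5,7-dien-3-one cycloadduct of 22 and 23 (bridgehead configuration undefined; not isolated) | O=C1OC2C(C(=O)OC)=CC1C(O[Si](C(C)C)(C(C)C)C(C)C)=C2[C@H]1C2=C(O[C@H]1C(C)(C)O[Si](CC)(CC)CC)C[C@@H](O[Si](C)(C)C(C)(C)C)CC2=O | intermediate
25 | methyl 3-[(2R,3S,6R)-6-(tert-butyldimethylsilyloxy)-4-oxo-2-[2-(triethylsilyloxy)propan-2-yl]-2,3,4,5,6,7-hexahydro-1-benzofuran-3-yl]-4-(triisopropylsilyloxy)benzoate | COC(=O)c1ccc(O[Si](C(C)C)(C(C)C)C(C)C)c([C@H]2C3=C(O[C@H]2C(C)(C)O[Si](CC)(CC)CC)C[C@@H](O[Si](C)(C)C(C)(C)C)CC3=O)c1 | intermediate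
26 | 3-phenylpropanal | O=CCCc1ccccc1 | starting material
27 | 7-(1-hydroxy-3-phenylpropyl) derivative of 25 (2R,3S,6S; mixture at C7 and the carbinol carbon) | COC(=O)c1ccc(O[Si](C(C)C)(C(C)C)C(C)C)c([C@H]2C3=C(O[C@H]2C(C)(C)O[Si](CC)(CC)CC)C(C(O)CCc2ccccc2)[C@@H](O[Si](C)(C)C(C)(C)C)CC3=O)c1 | intermediate
28 | 7-(3-phenylpropanoyl) derivative of 25 (2R,3S,6S; C7 labile; not isolated) | COC(=O)c1ccc(O[Si](C(C)C)(C(C)C)C(C)C)c([C@H]2C3=C(O[C@H]2C(C)(C)O[Si](CC)(CC)CC)C(C(=O)CCc2ccccc2)[C@@H](O[Si](C)(C)C(C)(C)C)CC3=O)c1 | intermediate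
29 | 7-chloro-7-(3-phenylpropanoyl) derivative of 25 (2R,3S,6S; C7 not controlled) | COC(=O)c1ccc(O[Si](C(C)C)(C(C)C)C(C)C)c([C@H]2C3=C(O[C@H]2C(C)(C)O[Si](CC)(CC)CC)C(Cl)(C(=O)CCc2ccccc2)[C@@H](O[Si](C)(C)C(C)(C)C)CC3=O)c1 | intermediate
30 | 4-O-methyl oxocarbenium tetrafluoroborate of 29 (1,3-dialkoxyallyl cation over C4, C3a and C7a; not isolated) | COC(=O)c1ccc(O[Si](C(C)C)(C(C)C)C(C)C)c([C@H]2C3=C(OC)C[C@H](O[Si](C)(C)C(C)(C)C)C(Cl)(C(=O)CCc4ccccc4)C3=[O+][C@H]2C(C)(C)O[Si](CC)(CC)CC)c1.F[B-](F)(F)F | intermediate
31 | methyl 3-[(2R,3S,6S)-6-(tert-butyldimethylsilyloxy)-7-chloro-4-methoxy-7-(3-phenylpropanoyl)-2-[2-(triethylsilyloxy)propan-2-yl]-2,3,6,7-tetrahydro-1-benzofuran-3-yl]-4-(triisopropylsilyloxy)benzoate (C7 not controlled) | COC(=O)c1ccc(O[Si](C(C)C)(C(C)C)C(C)C)c([C@H]2C3=C(O[C@H]2C(C)(C)O[Si](CC)(CC)CC)C(Cl)(C(=O)CCc2ccccc2)[C@@H](O[Si](C)(C)C(C)(C)C)C=C3OC)c1 | intermediate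
32 | methyl 3-[(2R,3S,6S,7S)-6-(tert-butyldimethylsilyloxy)-4-methoxy-7-(3-phenylpropanoyl)-2-[2-(triethylsilyloxy)propan-2-yl]-2,3,6,7-tetrahydro-1-benzofuran-3-yl]-4-(triisopropylsilyloxy)benzoate | COC(=O)c1ccc(O[Si](C(C)C)(C(C)C)C(C)C)c([C@H]2C3=C(O[C@H]2C(C)(C)O[Si](CC)(CC)CC)[C@@H](C(=O)CCc2ccccc2)[C@@H](O[Si](C)(C)C(C)(C)C)C=C3OC)c1 | intermediate
33 | methyl 4-hydroxy-3-[(2R,3S,6S,7S)-6-hydroxy-2-(2-hydroxypropan-2-yl)-4-methoxy-7-(3-phenylpropanoyl)-2,3,6,7-tetrahydro-1-benzofuran-3-yl]benzoate | COC(=O)c1ccc(O)c([C@H]2C3=C(O[C@H]2C(C)(C)O)[C@@H](C(=O)CCc2ccccc2)[C@@H](O)C=C3OC)c1 | target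

## Step count and steps least certain to work

Total: 19 steps. Longest linear sequence: 15 steps (steps 5 to 19, from phloroglucinol); the epoxide arm (steps 1 to 4) joins at step 10.

Step 14 (key step). The likeliest failure is thermal decay of the ynol ether (silyl shift to a silyl ketene, or hydrolysis) outrunning a cycloaddition that is slowed by the secondary C3 substituent on the reacting carbon. Fallback, from 22 back to 25: the ynol ether would be hydrated (wet MeCN, catalytic acid) to the triisopropylsilyl ester of the C3 acetic acid F1. Soft enolization (iPr3SiOTf, Et3N), which also silylates the ring ketone, would give the ketene bis(triisopropylsilyl) acetal F2. This electron-rich alkene would be heated with 23; it should add with the same orientation, lose CO2 and then triisopropylsilanol to give the arene, and a mild acidic work-up of the ring dienol ether would return 25.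

Step 10. The hindered vinyllithium may act as a base or open the epoxide in the SN2' sense to an allene, and the crowded C3–C3a bond may form slowly. Fallback, from 7 and 9 back to 18:
- 7 would be desilylated (K2CO3, MeOH) to the terminal alkynyl epoxide F3.
- 9 would be silylated to 5-(tert-butyldimethylsilyloxy)cyclohexane-1,3-dione F4.
- The caesium enolate of F4 (Cs2CO3, DMF, 50 °C) would open F3 at the propargylic carbon to the hydroxy dione F5.
- Pyridinium p-toluenesulfonate would cyclize F5 to 18 together with its C6 epimer F6, because the dione no longer remembers which carbonyl should receive O1.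
- The two would be separated by chromatography, and F6 returned to the mixture by hydrolytic equilibration.

Step 15. Deprotonation may occur at C5 instead of C7, or the dienolate may expel the C6 silyloxy group (vinylogous elimination, then aromatization). Fallback, from 25 back to 27: equilibrating soft enolization (tBuMe2SiOTf, Et3N, rt) would be used to reach the linear silyl dienol ether F7, and a BF3·OEt2-mediated vinylogous Mukaiyama aldol reaction with 26 at −78 °C would then form the C7–C bond without any metal enolate.

Step 16. Ketone 28 can lose the C6 silyloxy group by elimination through its acidic C7–H before it is chlorinated, which aromatizes ring C. Fallback, from 27 back to 31: after the oxidation, 28 would be trapped by O-methylation (Me3OBF4, then iPr2NEt, which here removes the C7 proton) as the conjugated dienol ether F8. N-Chlorosuccinimide should then attack C7, the β-carbon of the ring B enol ether, and loss of the C5 proton would give 31 directly.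

Step 18. The samarium enolate may eliminate the C6 silyloxy group before it is protonated, or protonation may occur at C5 or C3a and give the conjugated isomer. Fallback, from 31 back to 32: the chloride would be removed by a radical chain (Bu3SnH, Et3B, air, toluene, −78 °C). The C7 radical cannot expel the neighbouring oxygen and should take hydrogen on the face away from the silyloxy group. This makes no new compound.

## Further compounds

F1 | step 14 | triisopropylsilyl 2-[(2R,3S,6R)-6-(tert-butyldimethylsilyloxy)-4-oxo-2-[2-(triethylsilyloxy)propan-2-yl]-2,3,4,5,6,7-hexahydro-1-benzofuran-3-yl]acetate | CC(C)[Si](C(C)C)(C(C)C)OC(=O)C[C@H]1C2=C(O[C@H]1C(C)(C)O[Si](CC)(CC)CC)C[C@@H](O[Si](C)(C)C(C)(C)C)CC2=O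
F2 | step 14 | ketene bis(triisopropylsilyl) acetal of F1 with the ring ketone as its triisopropylsilyl dienol ether | CC(C)[Si](C(C)C)(C(C)C)OC(O[Si](C(C)C)(C(C)C)C(C)C)=C[C@H]1C2=C(O[C@H]1C(C)(C)O[Si](CC)(CC)CC)C[C@@H](O[Si](C)(C)C(C)(C)C)C=C2O[Si](C(C)C)(C(C)C)C(C)C
F3 | step 10 | (2S,3R)-2-ethynyl-3-[2-(triethylsilyloxy)propan-2-yl]oxirane | C#C[C@@H]1O[C@H]1C(C)(C)O[Si](CC)(CC)CC
F4 | step 10 | 5-(tert-butyldimethylsilyloxy)cyclohexane-1,3-dione | O=C1CC(O[Si](C)(C)C(C)(C)C)CC(=O)C1
F5 | step 10 | 5-(tert-butyldimethylsilyloxy)-2-[(3R,4R)-4-hydroxy-5-methyl-5-(triethylsilyloxy)hex-1-yn-3-yl]cyclohexane-1,3-dione | O=C1CC(O[Si](C)(C)C(C)(C)C)CC(=O)C1[C@H](C#C)[C@@H](O)C(C)(C)O[Si](CC)(CC)CC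
F6 | step 10 | (2R,3S,6S)-6-(tert-butyldimethylsilyloxy)-3-ethynyl-2-[2-(triethylsilyloxy)propan-2-yl]-3,5,6,7-tetrahydro-1-benzofuran-4(2H)-one (C6 epimer of 18) | C#C[C@H]1C2=C(O[C@H]1C(C)(C)O[Si](CC)(CC)CC)C[C@H](O[Si](C)(C)C(C)(C)C)CC2=O
F7 | step 15 | 4-O-tert-butyldimethylsilyl dienol ether of 25 with C3a=C4 and C7a=C7 double bonds | COC(=O)c1ccc(O[Si](C(C)C)(C(C)C)C(C)C)c([C@H]2C3=C(O[Si](C)(C)C(C)(C)C)C[C@H](O[Si](C)(C)C(C)(C)C)C=C3O[C@H]2C(C)(C)O[Si](CC)(CC)CC)c1
F8 | step 16 | methyl 3-[(2R,3S,6S)-6-(tert-butyldimethylsilyloxy)-4-methoxy-7-(3-phenylpropanoyl)-2-[2-(triethylsilyloxy)propan-2-yl]-2,3,5,6-tetrahydro-1-benzofuran-3-yl]-4-(triisopropylsilyloxy)benzoate (conjugated dienol ether, C3a=C4 and C7=C7a) | COC(=O)c1ccc(O[Si](C(C)C)(C(C)C)C(C)C)c([C@H]2C3=C(OC)C[C@H](O[Si](C)(C)C(C)(C)C)C(C(=O)CCc4ccccc4)=C3O[C@H]2C(C)(C)O[Si](CC)(CC)CC)c1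
F0 | step 18 | none | none
A1 | alternative 1 | methyl 4-hydroxy-3-[(2R,3S)-2-(2-hydroxypropan-2-yl)-4-(1-methoxyvinyl)-5-[(3S,4S)-1-oxo-1-(2-phenylethyl)-4-(triethylsilyloxy)hex-5-en-3-yl... ring B diene precursor of the metathesis: 1-methoxyvinyl on C3a, 3-(triethylsilyloxy)pent-4-en-2-yl ketone chain on C7a] benzoate | COC(=O)c1ccc(O)c([C@H]2C(C(=C)OC)=C(O[C@H]2C(C)(C)O)[C@@H](C(=O)CCc2ccccc2)[C@@H](O[Si](CC)(CC)CC)C=C)c1
A2 | alternative 1 | 6-O-triethylsilyl ether of 33 | COC(=O)c1ccc(O)c([C@H]2C3=C(O[C@H]2C(C)(C)O)[C@@H](C(=O)CCc2ccccc2)[C@@H](O[Si](CC)(CC)CC)C=C3OC)c1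
A3 | alternative 2 | methyl 3,4-didehydrobenzoate (aryne) | COC(=O)C1=CC#CC=C1
A4 | alternative 2 | (4S)-2,2,5,5-tetramethyl-1,3-dioxolane-4-carbaldehyde | O=C[C@H]1OC(C)(C)OC1(C)C
A5 | alternative 2 | (5S)-5-(tert-butyldimethylsilyloxy)-3-methoxycyclohex-2-en-1-one | COC1=CC(=O)C[C@@H](O[Si](C)(C)C(C)(C)C)C1
A6 | alternative 2 | methyl 4-hydroxy-3-[(4-silyloxy-2-methoxy-6-oxocyclohex-1-enyl)(2,2,5,5-tetramethyl-1,3-dioxolan-4-yl)methyl]benzoate | COC(=O)c1ccc(O)c([C@H]([C@H]2OC(C)(C)OC2(C)C)C2=C(OC)C[C@H](O[Si](C)(C)C(C)(C)C)CC2=O)c1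
A7 | alternative 3 | methyl 4-(tert-butyldimethylsilyloxy)-3-{diazo[(4R)-4-(tert-butyldimethylsilyloxy)-2-[2-methyl-2-(triethylsilyloxy)propoxy]-6-oxocyclohex-1-en-1-yl]methyl}benzoate | COC(=O)c1ccc(O[Si](C)(C)C(C)(C)C)c(C(=[N+]=[N-])C2=C(OCC(C)(C)O[Si](CC)(CC)CC)C[C@@H](O[Si](C)(C)C(C)(C)C)CC2=O)c1
A8 | alternative 3 | tert-butyldimethylsilyl analogue of 25 (aryl silyl ether) | COC(=O)c1ccc(O[Si](C)(C)C(C)(C)C)c([C@H]2C3=C(O[C@H]2C(C)(C)O[Si](CC)(CC)CC)C[C@@H](O[Si](C)(C)C(C)(C)C)CC3=O)c1
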